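If the substrate falls by one first-order law, one constant tells how much of it has reacted at any time, so we try that on these flasks. Each holds substrate, partner and scavenger, and the single product is the other species read.

common to all: substrate 0.40 M
- beta: partner 0.44 M; scavenger 0.076 M; run made earlier
- alpha: partner 0.44 M; scavenger 0.17 M; run made earlier
- ash: partner 0.440 M; scavenger 0.270 M; time 15 min
- birch: partner 0.440 M; scavenger 0.120 M; time 15 min
- oak: partner 0.440 M; scavenger 0.180 M; time 15 min

- beta (time / min: substrate / %, single product / %): 2.00: 36, 12; 4.00: 17, 14; 6.00: 7, 18; 8.00: 4, 16; 10.0: 3, 16; 12.0: 2, 19; 15.0: 2, 12
- alpha (time / min: substrate / %, single product / %): 2.00: 38, 10; 4.00: 15, 16; 6.00: 9, 15; 8.00: 2, 19; 10.0: 3, 15; 12.0: 4, 19; 15.0: 3, 20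

(readings scatter by 2 percentage points)

- what has gone from substrate into another species counts as reacted, even if it can come back

1. part of the substrate that has reacted at the end, ash
2. part of the substrate that has reacted at the end, birch
3. part of the substrate that has reacted at the end, oak
4. what raising the concentration of scavenger from its lowest to its highest value here does to the part of the substrate that has reacted (changes below 5 percentage points count as none) (it rises / it falls / no change)

From the mean of the two substrate readings at 4.00 min we read 0.458 /min: this is the apparent first-order constant, the substrate's fractional loss per minute, frozen at this early reading. Held to 15 min, it leaves 0.104%, which gives a bound from above of 99.9% reacted.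

The late readings stand higher, though. From 8.00 min on, the substrate averages 2.75% with 0.076 M of scavenger and 3.00% with 0.17 M, a gap smaller than the scatter of 2 percentage points. We take their mean, 2.88%, which is more than the constant leaves. One scatter either side gives a bound from below of 95.1% and tightens the top to 99.1%. We commit to 97.1% for ash, birch and oak. This bracket is narrower than the margin of 5 points, so we expect no change, though ash lies beyond the tested scavenger.

The forecast gave 97% for ash, 97.5% for birch and 97.5% for oak, with no change, inside our bracket, judging that “scavenger amount does not appear to limit it”.

The flask gives 95.2% for ash, 96.9% for birch and 96.2% for oak, a change of −1.7 points, so no change; our lower bound stood at 95.1%.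

    partner + single product → over-reaction product (k = 0.0300 /M/min)
    substrate + partner → single product + released group (k = 0.260 /M/min)
    partner + single product → double product + released group (k = 0.00730 /M/min)
    substrate + released group ⇌ idle adduct, settled at all times (K = 520 /M)
    substrate + partner → other mono adduct + released group (k = 0.410 /M/min)
    scavenger + released group → scavenged by-product (k = 2.00 /M/min)
    partner + other mono adduct → double product + released group (k = 0.310 /M/min)

At the end of ash, 44.5% of the substrate stands as idle adduct, which counts as reacted although it can come back. Our constant reaches the 4.8% of free substrate left in ash after 6.63 min, while ash holds that amount at 15 min. For ash read at 6.0 min, the constant gives 93.6% reacted; the computed flask gives 91.1%.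

(The earlier runs and the new flask stem from a simulated flask with made-up constants, and the scatter is random.)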